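In the ash flask each millimole of target standing has cost one of substrate and one of partner. The ash charge holds 240 mM of partner against 290 mM of substrate, less of it, so partner is the limiting reagent and you keep the ledger in partner.

| flask | substrate | partner | catalyst | time |
|---|---|---|---|---|
| elm | 120 mM | 240 mM | 2.40 mM |  |
| larch | 120 mM | 120 mM | 2.40 mM |  |
| maple | 180 mM | 240 mM | 2.40 mM |  |
| cedar | 120 mM | 240 mM | 4.80 mM |  |
| ash | 290 mM | 240 mM | 2.40 mM | 95 min |

| elm run: time / min | elm run: [target] / mM | larch run: time / min | larch run: [target] / mM | maple run: time / min | maple run: [target] / mM | cedar run: time / min | cedar run: [target] / mM |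
|---|---|---|---|---|---|---|---|
| 19 | 19.8 | 19 | 10.0 | 19 | 22.0 | 19 | 29.5 |
| 38 | 29.7 | 38 | 18.1 | 38 | 37.7 | 38 | 46.3 |
| 57 | 35.5 | 57 | 21.1 | 57 | 42.9 | 57 | 54.0 |
| 76 | 39.1 | 76 | 28.1 | 76 | 47.5 | 76 | 57.5 |
| 95 | 40.3 | 95 | 30.1 | 95 | 48.9 | 95 | 57.2 |

(readings scatter by 1 mM)

* the exponent of [substrate] in the starting rate at the charge of the elm run (at the point where two percent of the substrate have become target) (one fixed amount of target, the same in the runs compared)
* the exponent of [catalyst] in the starting rate at the charge of the elm run (at the point where two percent of the substrate have become target)
* target in the ash run at 95 min, as a share of the substrate charged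

- Overall: substrate + partner -> target, with catalyst as catalyst.
- Constant volume, constant temperature.
- What is held in complexes is read along with the free species.
- "The second partner" is partner.
- An order is taken over about fifteen percent of the charge, up and down.

The first entry is the ceiling: all the partner turned to target would come to 82.8% of the substrate charged. Elm gains 1.20 mM over its last interval and stands at 40.3 mM from 120 mM of substrate.

So the second entry must come from the readings. Replace each curve by its mean rate, the last reading over its time: elm 0.424 mM min⁻¹, maple 0.515 mM min⁻¹. Elm, maple and ash share their partner and catalyst charges. I call the reach exponent, the power of the substrate step that carries one mean rate to the other with those two held, 0.477.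

A mean hides the shape: elm's first interval ran at 1.04 mM min⁻¹, faster than its mean. But the exponent needs just that both curves keep one shape, and the reading before last gives 0.480. The scatter puts 0.0793 on it.

Carried to ash, the mean rate is 0.646 mM min⁻¹, so 61.4 mM of target at 95 min. That is 21.2% of the substrate, give or take 1.5 percentage points. The books then read 61.4 mM of partner in target and 179 mM elsewhere, and target readings can't say where. I take the exponent as the substrate order too. Cedar over elm at the first reading gives a catalyst order of 0.575, as read from those two scattered readings.

The forecast gave 0.5 and 0.5 for the orders and 20.7% for ash, holding that “the catalyst is dying”, and its catalyst order stands lower than mine.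

The flask gives 0.44 in substrate, 0.69 in catalyst and 21.5% in ash, against my 21.2%.

    catalyst + substrate ⇌ catalyst-substrate complex, settled at all times (62.60 M⁻¹)
    catalyst-substrate complex + partner → target + catalyst + by-product (1.698 M⁻¹ min⁻¹)
    target + partner → side product (0.07740 M⁻¹ min⁻¹)
    substrate + partner → target (0.01476 M⁻¹ min⁻¹)

The ash ledger carries a second charge on the partner. Because target and partner turn into side product, the ash flask ends at 21.5% of its substrate, where without that step it stands at 40.4%. Each side product has cost two partners, one to make the target and one to lose it, and 62.3 mM of target remains standing. On maple, the reach exponent takes elm's starting rate of 1.2 mM min⁻¹ to 1.47 mM min⁻¹, and maple's simulated rate is 1.5 mM min⁻¹.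

(The numbers in the tables are simulated for substances that don't exist, and the scatter is random.)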